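The earlier runs and the new flask are simulated with made-up constants, and the scatter is random.

In both earlier runs the logarithm of the fraction of substrate left falls close to a straight line, so its slope stays nearly the same as the flask empties, and we build on that invariant.

| flask | substrate | partner | protic impurity | temperature | remark | time |
|---|---|---|---|---|---|---|
| east | 0.025 M | 0.035 M | 1 mM | −10 °C | run made earlier |  |
| south-west | 0.10 M | 0.035 M | 1 mM | 10 °C | run made earlier |  |
| Monday's | 0.050 M | 0.0350 M | 1.00 mM | 10 °C |  | 8.0 min |
| Sunday's | 0.050 M | 0.0350 M | 1.00 mM |  | at −5 °C until 6.0 min, from then on at 25 °C | 8.0 min |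
| Tuesday's | 0.050 M | 0.0350 M | 1.00 mM | 25 °C |  | 8.0 min |
| Thursday's | 0.050 M | 0.0350 M | 1.00 mM | −5 °C |  | 8.0 min |

| run | time / min | target / % | substrate / % |
|---|---|---|---|
| east | 4.00 | 0 | 88.2 |
| east | 8.00 | 0.7 | 79.3 |
| east | 10.0 | 3.9 | 74.2 |
| east | 15.0 | 6.3 | 65.7 |
| east | 20.0 | 9.6 | 59.0 |
| east | 25.0 | 14.3 | 48.6 |
| south-west | 0.500 | 0 | 84.4 |
| south-west | 1.33 | 3.1 | 62.8 |
| south-west | 2.50 | 10.0 | 40.7 |
| south-west | 4.00 | 17.8 | 23.2 |
| south-west | 6.00 | 21.2 | 12.8 |
| south-west | 8.00 | 24.3 | 5.5 |
| south-west | 10.0 | 27.1 | 2.4 |

(scatter of a reading: 1 percentage point)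



- the flask with the highest amount of target, in percent of the substrate charged ("all alike" if they lie within 1.5 percentage points) (Monday's / Sunday's / Tuesday's / Thursday's / all alike)
- final target, as a percentage of the substrate charged, in Monday's
- final target, as a percentage of the substrate charged, in Sunday's
- final target, as a percentage of the substrate charged, in Tuesday's
- final target, as a percentage of the substrate charged, in Thursday's

We take the slope from one reading in each run: 0.0289 min⁻¹ in the east run and 0.365 min⁻¹ in the south-west run. These two temperatures give an activation energy of 78.6 kJ mol⁻¹, hence 0.0564 min⁻¹ at −5 °C and 1.96 min⁻¹ at 25 °C.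

A first-order loss feels the rate constant through its mean over the run, so the curve of Sunday's temperature can be replaced by that mean without error. Sunday's has then been through 4.26 substrate lifetimes. We call this count N, the mean rate constant times the time, and it is the Damköhler number of the first step. Monday's stands at 2.92, Tuesday's at 15.7 and Thursday's at 0.451. The fraction of substrate left is e to the minus N, which is 63.7% in Thursday's.

N is larger in Tuesday's than in Sunday's, larger in Sunday's than in Monday's, and larger in Monday's than in Thursday's, and we commit to that order for target as well. But is one number enough? N counts substrate leaving, not target arriving. The south-west run at 2.50 min has N of 0.912, more than the 0.722 of the east run at 25.0 min, yet it holds 10.0% of target against 14.3%. So the order for target remains a bet.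

The forecast names Tuesday's as highest, with 35% for Monday's, 34% for Sunday's, 38% for Tuesday's and 4% for Thursday's, and says “Tuesday's is essentially finished”.

The flasks give 35.1% for Monday's, 38.1% for Sunday's, 50.6% for Tuesday's and 5.51% for Thursday's, so Tuesday's is highest.

    substrate → intermediate (k = 0.0310 s⁻¹, Ea = 78.0 kJ mol⁻¹)
    2 intermediate → homo product (k = 0.240 M⁻¹ s⁻¹, Ea = 61.0 kJ mol⁻¹)
    2 substrate → homo dimer (k = 0.00160 M⁻¹ s⁻¹, Ea = 52.0 kJ mol⁻¹)
    partner + intermediate → target (k = 0.370 M⁻¹ s⁻¹, Ea = 63.0 kJ mol⁻¹)
    partner + protic impurity → quenched reagent (k = 91.0 M⁻¹ s⁻¹, Ea = 37.0 kJ mol⁻¹)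
    (constants at 25 °C)

Sunday's shows where N stops: e to the minus N gives 1.41%, and 1.73% of substrate stands there, yet 22.6% still waits as intermediate. Thursday's left for 80.0 min has N of 4.51, which gives 1.10% of substrate against a simulated 1.20%, with target at 46.4%. Of the temperature effects tried on the spread at the asked time, the largest single one sits on the step from partner and intermediate to target: with it taken away, the gap between Tuesday's and Thursday's shrinks from 45 percentage points to 2 points, against 20 points with temperature's action on the step from substrate to intermediate taken away.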